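**Retrosynthetic overview**

1. The target is siphonaxanthin 19-[(E)-dec-2-enoate] (carotenoid numbering; ring B = C1–C6 of the 3-hydroxy-β end, ring E = C1'–C6' of the 3'-hydroxy-ε end). The C19–O ester and the C9=C10 alkene are made together at the end by acylation and 1,3-transposition of a Morita–Baylis–Hillman carbinol, which comes from C9–C10 union of a ring-B vinyl ketone (C1–C9, C19) with a C27 polyene aldehyde (C10 to C7' plus ring E).
2. The C27 aldehyde comes from two-carbon Wittig homologation (C10, C11) of a C25 aldehyde, itself from a ring-E C15 phosphonium salt and the C10 dialdehyde (C11'=C12'); the C15 unit comes from a Julia–Kocienski olefination at C7'=C8'.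
3. The ring-B vinyl ketone comes from alkylation of lithiated methoxyallene (C8, C9, C19) with the ring-B allylic bromide (C7–C8 bond), then hydrolysis.
4. Both rings are formed first and in the same operation: one racemic keto ester, ethyl 2,6,6-trimethyl-4-oxocyclohex-2-ene-1-carboxylate, is the precursor of ring B and of ring E (enantiomeric CBS catalysts; for ring B the alkene is then moved to C5=C6). It is assembled from two molecules of acetone and one of ethyl acetoacetate in a one-pot three-component Knoevenagel–Michael–aldol [3+3] annulation that closes C1–C2 and C4–C5.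
5. Enabling feature: in ring B (and likewise ring E) the carbinol carbon C3 lies between two CH2 carbons, C2 and C4, which are bonded to the two methyl-bearing ring carbons C1 (quaternary, gem-dimethyl) and C5 (one methyl), while C6 between these carries the exocyclic carbon C7. C2–C3(O)–C4 is an acetone unit, C1 with its two methyls is a second acetone carbonyl carbon, and CH3–C5–C6–C7 is an acetoacetate unit.

Key step: step 1

Remark: TBS = tert-butyl(dimethyl)silyl, PT = 1-phenyl-1H-tetrazol-5-yl, RB = (4R)-4-(TBS-oxy)-2,6,6-trimethylcyclohex-1-en-1-yl, RE = (1R,4R)-4-(TBS-oxy)-2,6,6-trimethylcyclohex-2-en-1-yl; compound 5 is used as the racemate, polyenes are handled under argon in the dark, and any Z isomer from an olefination is equilibrated to E (I2 cat.).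

**Route**

Step 1
Reactants: 1 acetone (two molecules are incorporated; also the solvent), 2 ethyl acetoacetate
Product: 5 ethyl 2,6,6-trimethyl-4-oxocyclohex-2-ene-1-carboxylate (racemic), via ethyl 2-acetyl-3-methylbut-2-enoate 3 (not isolated), via ethyl 2-acetyl-3,3-dimethyl-5-oxohexanoate 4 (not isolated)
Conditions: pyrrolidine (0.3 equiv), AcOH (0.3 equiv), 4 Å molecular sieves, acetone (solvent), sealed tube, 70 °C
Reagents that add atoms: none
Why: Proposed new method: pyrrolidinium acetate converts acetone into its iminium ion and its enamine, so that a Knoevenagel condensation with 2 gives the doubly activated alkylidene 3, the enamine of a second acetone adds to 3 in a Michael reaction (bond C1–C2, quaternary C1, diketone 4), and the terminal enamine of the methyl ketone in 4 attacks the acetoacetate carbonyl C5 (bond C4–C5) with loss of water to the conjugated enone. The closest known reactions are the three-component cyclohexenone synthesis from an aldehyde and two β-keto ester units (Knoevenagel–Michael–aldol, as in the Hagemann ester synthesis) and the condensation of mesityl oxide with acetoacetic ester, which runs through the same diketone 4; new is a ketone as the carbonyl component of the one-pot version. The ring closes in a 6-(enolendo)-exo-trig aldol mode, and every event before the final dehydration is reversible, so the vinylogous β-keto ester 5 should be the thermodynamic sink. The only stereocentre (C6, α to the ester) is formed racemic on purpose, because each enantiomer is used later. The selectivity needed is the direction of the aldol step: the β-keto ester half of 4 rests as its conjugated enol or enamino ester and can act only as the electrophile at C5, so only the plain methyl ketone forms the nucleophilic enamine at C4. Self-condensation of acetone is tolerated, since mesityl oxide is converted into the same diketone 4 by Michael addition of 2, and isophorone is removed by distillation.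

Step 2
Reactants: 5 ethyl 2,6,6-trimethyl-4-oxocyclohex-2-ene-1-carboxylate (racemic)
Product: 6 ethyl (4S)-4-hydroxy-2,6,6-trimethylcyclohex-2-ene-1-carboxylate (both C1 epimers)
Conditions: (R)-2-methyl-CBS-oxazaborolidine (0.2 equiv), catecholborane, toluene, −78 °C
Reagents that add atoms: none
Why: Corey–Bakshi–Shibata reduction, in which the oxazaborolidine should deliver hydride to one face of the enone carbonyl (alkenyl arm as the large group) whatever the configuration of the remote ester-bearing carbon, so that both enantiomers of 5 give the (S)-allylic carbinol (C3 of ring B) while the ester and the C=C bond stay untouched.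

Step 3
Reactants: 6 ethyl (4S)-4-hydroxy-2,6,6-trimethylcyclohex-2-ene-1-carboxylate (both C1 epimers)
Product: 7 ethyl (4R)-4-hydroxy-2,6,6-trimethylcyclohex-1-ene-1-carboxylate
Conditions: NaOEt (0.3 equiv), EtOH, reflux
Reagents that add atoms: none
Why: Base-mediated conjugative double-bond migration through the ester dienolate (deprotonation at C6, reprotonation at C4) should move the alkene into the tetrasubstituted position next to the ester, erase the C6 centre so that both epimers converge, and leave C3 untouched (its descriptor changes from S to R only because the ranking of its two ring neighbours changes).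

Step 4
Reactants: 7 ethyl (4R)-4-hydroxy-2,6,6-trimethylcyclohex-1-ene-1-carboxylate
Product: 8 ethyl (4R)-4-(TBS-oxy)-2,6,6-trimethylcyclohex-1-ene-1-carboxylate
Conditions: TBSCl, imidazole, DMF, rt
Reagents that add atoms: tert-butyldimethylsilyl chloride, CC(C)(C)[Si](C)(C)Cl
Why: Standard silylation of the secondary alcohol, which protects C3–OH against the organolithium, bromination and acylation steps that follow.

Step 5
Reactants: 8 ethyl (4R)-4-(TBS-oxy)-2,6,6-trimethylcyclohex-1-ene-1-carboxylate
Product: 9 (RB)methanol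
Conditions: i-Bu2AlH, CH2Cl2, −78 → 0 °C
Reagents that add atoms: none
Why: 1,2-Reduction of the hindered conjugated ester by the aluminium hydride should give the allylic alcohol without touching the silyl ether or the tetrasubstituted alkene.

Step 6
Reactants: 9 (RB)methanol
Product: 10 (RB)methyl bromide
Conditions: CBr4, PPh3, CH2Cl2, 0 °C
Reagents that add atoms: carbon tetrabromide, BrC(Br)(Br)Br
Why: Appel bromination under neutral conditions should convert the primary allylic alcohol by SN2 displacement without allylic transposition or loss of the TBS ether, and the bromide is used at once.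

Step 7
Reactants: 10 (RB)methyl bromide, 11 methoxyallene
Product: 14 1-(RB)but-3-en-2-one, via 1-lithio-1-methoxyallene 12 (not isolated), via 2-methoxy-1-(RB)buta-2,3-diene 13 (not isolated)
Conditions: 11, n-BuLi, THF, −40 °C; then 10, −78 → −20 °C; then 0.5 M aq H2SO4, THF, 0 °C
Reagents that add atoms: water, O
Why: Lithiated methoxyallene is an acryloyl anion equivalent that should be alkylated at its oxygen-bearing carbon by SN2 at the primary allylic bromide (bond C7–C8), and mild acid hydrolysis of the allenyl enol ether then gives the vinyl ketone while the secondary TBS ether survives the cold dilute acid.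

Step 8
Reactants: 5 ethyl 2,6,6-trimethyl-4-oxocyclohex-2-ene-1-carboxylate (racemic)
Product: 15 ethyl (1R,4R)-4-hydroxy-2,6,6-trimethylcyclohex-2-ene-1-carboxylate (trans)
Conditions: (S)-2-methyl-CBS-oxazaborolidine (0.2 equiv), catecholborane, toluene, −78 °C; chromatography
Reagents that add atoms: none
Why: Corey–Bakshi–Shibata reduction with the enantiomeric catalyst should set the (R)-allylic carbinol (C3' of ring E) by reagent control, so that the (1R) half of racemic 5 gives the trans isomer 15 with the C6' configuration of the target, while the cis epimer from the (1S) half is removed by chromatography.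

Step 9
Reactants: 15 ethyl (1R,4R)-4-hydroxy-2,6,6-trimethylcyclohex-2-ene-1-carboxylate
Product: 16 ethyl (1R,4R)-4-(TBS-oxy)-2,6,6-trimethylcyclohex-2-ene-1-carboxylate
Conditions: TBSCl, imidazole, DMF, rt
Reagents that add atoms: tert-butyldimethylsilyl chloride, CC(C)(C)[Si](C)(C)Cl
Why: Standard silylation under weakly basic conditions that should not epimerize the ester α-centre or move the ring alkene.

Step 10
Reactants: 16 ethyl (1R,4R)-4-(TBS-oxy)-2,6,6-trimethylcyclohex-2-ene-1-carboxylate
Product: 17 (RE)methanol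
Conditions: i-Bu2AlH, CH2Cl2, −78 °C
Reagents that add atoms: none
Why: Aluminium hydride reduction of the ester is non-basic, so the adjacent stereocentre C6' and the position of the ring alkene should be preserved.

Step 11
Reactants: 17 (RE)methanol
Product: 18 5-{[(RE)methyl]sulfanyl}-1-phenyl-1H-tetrazole
Conditions: 1-phenyl-1H-tetrazole-5-thiol, PPh3, DIAD, THF, 0 °C → rt
Reagents that add atoms: 1-phenyl-1H-tetrazole-5-thiol, Sc1nnnn1-c2ccccc2
Why: Mitsunobu thioetherification replaces the primary hydroxyl by SN2 at C7' and does not touch the two ring stereocentres.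

Step 12
Reactants: 18 5-{[(RE)methyl]sulfanyl}-1-phenyl-1H-tetrazole
Product: 19 5-{[(RE)methyl]sulfonyl}-1-phenyl-1H-tetrazole
Conditions: (NH4)6Mo7O24·4H2O (cat.), 30% aq H2O2, EtOH, 0 °C → rt
Reagents that add atoms: hydrogen peroxide, OO
Why: Molybdate-catalysed peroxide oxidation of a sulfide to the sulfone is chemoselective over a trisubstituted alkene and a silyl ether.

Step 13
Reactants: 19 5-{[(RE)methyl]sulfonyl}-1-phenyl-1H-tetrazole, 20 ethyl (2E)-3-methyl-4-oxobut-2-enoate
Product: 22 ethyl (2E,4E)-3-methyl-5-(RE)penta-2,4-dienoate, via potassium salt of the sulfone 21 (not isolated)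
Conditions: KN(SiMe3)2, DME, −78 °C; then 20, −78 °C → rt
Reagents that add atoms: none
Why: Julia–Kocienski olefination should form the C7'=C8' bond with E selectivity, the carbanion sits on C7' and not on the stereocentre C6' so that no epimerization is expected, and the 9'E geometry is brought in with aldehyde 20.

Step 14
Reactants: 22 ethyl (2E,4E)-3-methyl-5-(RE)penta-2,4-dienoate
Product: 23 (2E,4E)-3-methyl-5-(RE)penta-2,4-dien-1-ol
Conditions: i-Bu2AlH, CH2Cl2, −78 °C
Reagents that add atoms: none
Why: 1,2-Reduction of the dienoate to the dienol by the aluminium hydride leaves the diene geometry and the silyl ether intact.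

Step 15
Reactants: 23 (2E,4E)-3-methyl-5-(RE)penta-2,4-dien-1-ol
Product: 24 [(2E,4E)-3-methyl-5-(RE)penta-2,4-dien-1-yl]triphenylphosphonium bromide
Conditions: PPh3·HBr, CH2Cl2, rt
Reagents that add atoms: triphenylphosphine hydrobromide, [Br-].[PH+](c1ccccc1)(c2ccccc2)c3ccccc3
Why: Standard preparation of a Wittig salt from an allylic alcohol, in which the easily formed pentadienyl cation is captured by the phosphine at the terminal carbon C11' while the less ionizable ring silyl ether should remain.

Step 16
Reactants: 24 [(2E,4E)-3-methyl-5-(RE)penta-2,4-dien-1-yl]triphenylphosphonium bromide, 25 (2E,4E,6E)-2,7-dimethylocta-2,4,6-trienedial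
Product: 26 (all-E)-2,7,11-trimethyl-13-(RE)trideca-2,4,6,8,10,12-hexaenal (C25 aldehyde)
Conditions: 25 (3 equiv), NaOMe, MeOH/CH2Cl2, 0 °C → rt; then I2 (cat.), CH2Cl2, rt
Reagents that add atoms: none
Why: Wittig olefination of the semistabilized ylide with an excess of the symmetrical dialdehyde should give mono-condensation at C11'=C12', and the Z isomer is equilibrated to E with iodine.

Step 17
Reactants: 26 (all-E)-2,7,11-trimethyl-13-(RE)trideca-2,4,6,8,10,12-hexaenal, 27 (1,3-dioxolan-2-ylmethyl)triphenylphosphonium bromide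
Product: 29 (all-E)-4,9,13-trimethyl-15-(RE)pentadeca-2,4,6,8,10,12,14-heptaenal (C27 aldehyde), via C27 vinyl dioxolane 28 (not isolated)
Conditions: LiOMe, DMF, 80 °C; then 1 M aq HCl, THF, rt
Reagents that add atoms: water, O
Why: Wittig two-carbon homologation with the dioxolanylmethyl ylide stops cleanly after one extension because the new aldehyde is masked as an acetal, and the brief acid hydrolysis that frees it should also equilibrate the new C11=C12 bond to E.

Step 18
Reactants: 14 1-(RB)but-3-en-2-one, 29 (all-E)-4,9,13-trimethyl-15-(RE)pentadeca-2,4,6,8,10,12,14-heptaenal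
Product: 30 (all-E)-4-hydroxy-7,12,16-trimethyl-3-methylidene-1-(RB)-18-(RE)octadeca-5,7,9,11,13,15,17-heptaen-2-one (both C4 epimers)
Conditions: 14 (2.5 equiv), quinuclidine (0.5 equiv), MeOH (2 equiv), THF, rt, dark
Reagents that add atoms: none
Why: Morita–Baylis–Hillman reaction, in which the amine adds to the vinyl ketone, the resulting enolate adds 1,2 to the aldehyde (bond C9–C10) and the amine is eliminated; the new carbinol centre C10 forms without control and is removed in step 19.

Step 19
Reactants: 30 (all-E)-4-hydroxy-7,12,16-trimethyl-3-methylidene-1-(RB)-18-(RE)octadeca-5,7,9,11,13,15,17-heptaen-2-one, 31 (2E)-dec-2-enoic acid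
Product: 33 (3R,3'R,6'R)-3,3'-bis(TBS-oxy)-8-oxo-7,8-dihydro-β,ε-caroten-19-yl (2E)-dec-2-enoate, via C10 dec-2-enoate of the carbinol 32 (not isolated)
Conditions: DCC, DMAP (0.2 equiv), CH2Cl2, 0 °C → rt; then DABCO (0.3 equiv), THF, 40 °C, dark
Reagents that add atoms: none
Why: Steglich esterification followed by the amine-catalysed SN2'–SN2' 1,3-transposition known for Morita–Baylis–Hillman esters should carry the acyloxy group from C10 to C19, driven by conjugation of the new C9=C10 bond with both the ketone and the polyene, with the E geometry (C11 trans to the C8 carbonyl) as the thermodynamic outcome.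

Step 20
Reactants: 33 (3R,3'R,6'R)-3,3'-bis(TBS-oxy)-8-oxo-7,8-dihydro-β,ε-caroten-19-yl (2E)-dec-2-enoate
Product: 34 (3R,3'R,6'R)-3,3'-dihydroxy-8-oxo-7,8-dihydro-β,ε-caroten-19-yl (2E)-dec-2-enoate (target)
Conditions: HF·pyridine, pyridine, THF, 0 °C → rt
Reagents that add atoms: none
Why: Buffered fluoride desilylation should free both ring hydroxyls without cleaving the allylic ester, adding to the enone or ionizing the allylic alcohol of ring E.

**Compound list**

1 | acetone | CC(C)=O | starting material
2 | ethyl acetoacetate | CCOC(=O)CC(C)=O | starting material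
3 | ethyl 2-acetyl-3-methylbut-2-enoate | CCOC(=O)C(C(C)=O)=C(C)C | intermediate
4 | ethyl 2-acetyl-3,3-dimethyl-5-oxohexanoate (racemic) | CCOC(=O)C(C(C)=O)C(C)(C)CC(C)=O | intermediate
5 | ethyl 2,6,6-trimethyl-4-oxocyclohex-2-ene-1-carboxylate (racemic) | CCOC(=O)C1C(C)=CC(=O)CC1(C)C | intermediate
6 | ethyl (4S)-4-hydroxy-2,6,6-trimethylcyclohex-2-ene-1-carboxylate (both C1 epimers) | CCOC(=O)C1C(C)=C[C@@H](O)CC1(C)C | intermediate
7 | ethyl (4R)-4-hydroxy-2,6,6-trimethylcyclohex-1-ene-1-carboxylate | CCOC(=O)C1=C(C)C[C@@H](O)CC1(C)C | intermediate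
8 | ethyl (4R)-4-(TBS-oxy)-2,6,6-trimethylcyclohex-1-ene-1-carboxylate | CCOC(=O)C1=C(C)C[C@@H](O[Si](C)(C)C(C)(C)C)CC1(C)C | intermediate
9 | (RB)methanol, [(4R)-4-(TBS-oxy)-2,6,6-trimethylcyclohex-1-en-1-yl]methanol | OCC1=C(C)C[C@@H](O[Si](C)(C)C(C)(C)C)CC1(C)C | intermediate
10 | (RB)methyl bromide, {[(1R)-4-(bromomethyl)-3,5,5-trimethylcyclohex-3-en-1-yl]oxy}(tert-butyl)dimethylsilane | BrCC1=C(C)C[C@@H](O[Si](C)(C)C(C)(C)C)CC1(C)C | intermediate
11 | methoxyallene (1-methoxypropa-1,2-diene) | COC=C=C | starting material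
12 | 1-lithio-1-methoxyallene | [Li]C(OC)=C=C | intermediate
13 | 2-methoxy-1-(RB)buta-2,3-diene | C=C=C(OC)CC1=C(C)C[C@@H](O[Si](C)(C)C(C)(C)C)CC1(C)C | intermediate
14 | 1-(RB)but-3-en-2-one | C=CC(=O)CC1=C(C)C[C@@H](O[Si](C)(C)C(C)(C)C)CC1(C)C | intermediate
15 | ethyl (1R,4R)-4-hydroxy-2,6,6-trimethylcyclohex-2-ene-1-carboxylate (trans) | CCOC(=O)[C@H]1C(C)=C[C@H](O)CC1(C)C | intermediate
16 | ethyl (1R,4R)-4-(TBS-oxy)-2,6,6-trimethylcyclohex-2-ene-1-carboxylate | CCOC(=O)[C@H]1C(C)=C[C@H](O[Si](C)(C)C(C)(C)C)CC1(C)C | intermediate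
17 | (RE)methanol, [(1R,4R)-4-(TBS-oxy)-2,6,6-trimethylcyclohex-2-en-1-yl]methanol | OC[C@H]1C(C)=C[C@H](O[Si](C)(C)C(C)(C)C)CC1(C)C | intermediate
18 | 5-{[(RE)methyl]sulfanyl}-1-phenyl-1H-tetrazole | C(Sc2nnnn2-c3ccccc3)[C@H]1C(C)=C[C@H](O[Si](C)(C)C(C)(C)C)CC1(C)C | intermediate
19 | 5-{[(RE)methyl]sulfonyl}-1-phenyl-1H-tetrazole | O=S(=O)(C[C@H]1C(C)=C[C@H](O[Si](C)(C)C(C)(C)C)CC1(C)C)c2nnnn2-c3ccccc3 | intermediate
20 | ethyl (2E)-3-methyl-4-oxobut-2-enoate | CCOC(=O)/C=C(\C)C=O | starting material
21 | potassium (RE)[(1-phenyl-1H-tetrazol-5-yl)sulfonyl]methanide | [K+].[CH-]([C@H]1C(C)=C[C@H](O[Si](C)(C)C(C)(C)C)CC1(C)C)S(=O)(=O)c2nnnn2-c3ccccc3 | intermediate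
22 | ethyl (2E,4E)-3-methyl-5-(RE)penta-2,4-dienoate | CCOC(=O)/C=C(\C)/C=C/[C@H]1C(C)=C[C@H](O[Si](C)(C)C(C)(C)C)CC1(C)C | intermediate
23 | (2E,4E)-3-methyl-5-(RE)penta-2,4-dien-1-ol | OC/C=C(\C)/C=C/[C@H]1C(C)=C[C@H](O[Si](C)(C)C(C)(C)C)CC1(C)C | intermediate
24 | [(2E,4E)-3-methyl-5-(RE)penta-2,4-dien-1-yl]triphenylphosphonium bromide | [Br-].C(/C=C(\C)/C=C/[C@H]1C(C)=C[C@H](O[Si](C)(C)C(C)(C)C)CC1(C)C)[P+](c2ccccc2)(c3ccccc3)c4ccccc4 | intermediate
25 | (2E,4E,6E)-2,7-dimethylocta-2,4,6-trienedial | O=C/C(C)=C/C=C/C=C(C)/C=O | starting material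
26 | (2E,4E,6E,8E,10E,12E)-2,7,11-trimethyl-13-(RE)trideca-2,4,6,8,10,12-hexaenal | O=C/C(C)=C/C=C/C=C(C)/C=C/C=C(C)/C=C/[C@H]1C(C)=C[C@H](O[Si](C)(C)C(C)(C)C)CC1(C)C | intermediate
27 | (1,3-dioxolan-2-ylmethyl)triphenylphosphonium bromide | [Br-].C1COC(O1)C[P+](c2ccccc2)(c3ccccc3)c4ccccc4 | starting material
28 | 2-[(3E,5E,7E,9E,11E,13E)-3,8,12-trimethyl-14-(RE)tetradeca-1,3,5,7,9,11,13-heptaen-1-yl]-1,3-dioxolane (E/Z at C1=C2 of the chain) | C1COC(O1)C=C/C(C)=C/C=C/C=C(C)/C=C/C=C(C)/C=C/[C@H]2C(C)=C[C@H](O[Si](C)(C)C(C)(C)C)CC2(C)C | intermediate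
29 | (2E,4E,6E,8E,10E,12E,14E)-4,9,13-trimethyl-15-(RE)pentadeca-2,4,6,8,10,12,14-heptaenal | O=C/C=C/C(C)=C/C=C/C=C(C)/C=C/C=C(C)/C=C/[C@H]1C(C)=C[C@H](O[Si](C)(C)C(C)(C)C)CC1(C)C | intermediate
30 | (5E,7E,9E,11E,13E,15E,17E)-4-hydroxy-7,12,16-trimethyl-3-methylidene-1-(RB)-18-(RE)octadeca-5,7,9,11,13,15,17-heptaen-2-one (both C4 epimers) | C=C(C(O)/C=C/C(C)=C/C=C/C=C(C)/C=C/C=C(C)/C=C/[C@H]1C(C)=C[C@H](O[Si](C)(C)C(C)(C)C)CC1(C)C)C(=O)CC2=C(C)C[C@@H](O[Si](C)(C)C(C)(C)C)CC2(C)C | intermediate
31 | (2E)-dec-2-enoic acid | CCCCCCC/C=C/C(=O)O | starting material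
32 | (5E,7E,9E,11E,13E,15E,17E)-7,12,16-trimethyl-3-methylidene-2-oxo-1-(RB)-18-(RE)octadeca-5,7,9,11,13,15,17-heptaen-4-yl (2E)-dec-2-enoate (both C4 epimers) | CCCCCCC/C=C/C(=O)OC(/C=C/C(C)=C/C=C/C=C(C)/C=C/C=C(C)/C=C/[C@H]1C(C)=C[C@H](O[Si](C)(C)C(C)(C)C)CC1(C)C)C(=C)C(=O)CC2=C(C)C[C@@H](O[Si](C)(C)C(C)(C)C)CC2(C)C | intermediate
33 | (3R,3'R,6'R)-3,3'-bis(TBS-oxy)-8-oxo-7,8-dihydro-β,ε-caroten-19-yl (2E)-dec-2-enoate | CCCCCCC/C=C/C(=O)OC\C(=C/C=C/C(C)=C/C=C/C=C(C)/C=C/C=C(C)/C=C/[C@H]1C(C)=C[C@H](O[Si](C)(C)C(C)(C)C)CC1(C)C)C(=O)CC1=C(C)C[C@@H](O[Si](C)(C)C(C)(C)C)CC1(C)C | intermediate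
34 | (3R,3'R,6'R)-3,3'-dihydroxy-8-oxo-7,8-dihydro-β,ε-caroten-19-yl (2E)-dec-2-enoate (CNP0332433.1) | CCCCCCC/C=C/C(=O)OC\C(=C/C=C/C(C)=C/C=C/C=C(C)/C=C/C=C(C)/C=C/[C@H]1C(C)=C[C@H](O)CC1(C)C)C(=O)CC1=C(C)C[C@@H](O)CC1(C)C | target

**Step count and risks**

Total: 20 steps. Longest linear sequence: 14 steps (step 1, steps 8–17, steps 18–20).

Steps most likely to fail:

Step 1 (proposed new method). The Knoevenagel equilibrium with a ketone as the carbonyl partner may lie too far on the side of the starting materials. Self-condensation of acetone and sequestration of the amine as the enamino ester may then outrun the cross-annulation. Fallback (known chemistry, stepwise instead of one-pot): setting out from 1 and 2, the Knoevenagel condensation is run on its own with TiCl4 and pyridine in THF (0 °C to rt) and 3 is isolated by distillation. Mukaiyama–Michael addition of 2-(trimethylsilyloxy)propene to 3 (TiCl4, CH2Cl2, −78 °C) gives the diketone 4 after aqueous work-up. TsOH in refluxing toluene with removal of water then closes 4 to 5, where the route is rejoined. This fallback makes no compound outside the list (F0).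

Step 18. Addition of the ammonium enolate to a long, deactivated polyene aldehyde may be slow and reversible, and self-dimerization of the vinyl ketone (Rauhut–Currier) may consume it first. Fallback (stoichiometric conjugate addition–aldol–elimination instead of amine catalysis): setting out from 14 and 29, conjugate addition of Me2AlSeMe to 14 (toluene/CH2Cl2, −78 °C) gives the aluminium enolate at C9 regiospecifically. Trapping with 29 gives the aldol (5E,7E,9E,11E,13E,15E,17E)-4-hydroxy-7,12,16-trimethyl-3-[(methylselanyl)methyl]-1-(RB)-18-(RE)octadeca-5,7,9,11,13,15,17-heptaen-2-one F1. Oxidation with NaIO4 (aq THF, 0 °C) and syn-elimination of the selenoxide return to 30.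

Step 19. The doubly allylic ester may ionize, with loss of a proton or return of the carboxylate at remote positions of the polyene, and the 1,3-shift may stay incomplete. Fallback (metal π-allyl substitution instead of acyl transfer and amine-catalysed shift): setting out from 30, methyl chloroformate and pyridine (CH2Cl2, 0 °C) give the allylic carbonate (5E,7E,9E,11E,13E,15E,17E)-7,12,16-trimethyl-3-methylidene-2-oxo-1-(RB)-18-(RE)octadeca-5,7,9,11,13,15,17-heptaen-4-yl methyl carbonate F2. A zerovalent palladium catalyst, Pd(PPh3)4, with acid 31 in THF at rt then effects decarboxylative Tsuji–Trost substitution by the carboxylate at the unhindered terminus C19, which returns to 33.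

Further compounds
F0 | step 1 | none | none
F1 | step 18 | (5E,7E,9E,11E,13E,15E,17E)-4-hydroxy-7,12,16-trimethyl-3-[(methylselanyl)methyl]-1-(RB)-18-(RE)octadeca-5,7,9,11,13,15,17-heptaen-2-one | C[Se]CC(C(O)/C=C/C(C)=C/C=C/C=C(C)/C=C/C=C(C)/C=C/[C@H]1C(C)=C[C@H](O[Si](C)(C)C(C)(C)C)CC1(C)C)C(=O)CC2=C(C)C[C@@H](O[Si](C)(C)C(C)(C)C)CC2(C)C
F2 | step 19 | (5E,7E,9E,11E,13E,15E,17E)-7,12,16-trimethyl-3-methylidene-2-oxo-1-(RB)-18-(RE)octadeca-5,7,9,11,13,15,17-heptaen-4-yl methyl carbonate | COC(=O)OC(/C=C/C(C)=C/C=C/C=C(C)/C=C/C=C(C)/C=C/[C@H]1C(C)=C[C@H](O[Si](C)(C)C(C)(C)C)CC1(C)C)C(=C)C(=O)CC2=C(C)C[C@@H](O[Si](C)(C)C(C)(C)C)CC2(C)C
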